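# Glycyrrhizaisoflavone B by late catechol oxidation and oxa-6π closure of ring D

## Analysis of the target

Glycyrrhizaisoflavone B 18 is an isoflavone in which ring A is fused to the γ-pyrone ring C, C3 carries aryl ring B, and ring B is fused across C4'–C5' to a 2,2-dimethyl-2H-pyran, ring D. Ring A has a methyl ether on C5, peri to the C4 carbonyl, and a free hydroxyl on C7; ring B has a free hydroxyl on C3', the pyran oxygen on C4' and the styrene-type carbon C4'' on C5'. There is no stereocentre, because C2'' carries two methyl groups, so every problem of the synthesis is one of regiochemistry and chemoselectivity. The sensitive sites are the C3''=C4'' alkene of the chromene, which adds acid and electrophilic oxidants, the γ-pyrone, which hydroxide opens at C2, the C5 methyl ether, which chelating Lewis acids remove, and the free phenols. The difficulty lies in the 1,3,4,5-tetrasubstituted ring B with three different neighbours (hydroxyl, ring oxygen, ring carbon) and in keeping the C5 and C7 oxygens of ring A distinct. The strategy rests on reading ring D as the cyclised form of a 5'-prenyl-3',4'-catechol: only the O4'–C2'' bond and the C3''=C4'' unsaturation separate 18 from that catechol, and O4' is the only oxygen ortho to C5'.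

## Retrosynthetic reasoning

**Ring D (18 ⇒ 15).** The O4'–C2'' bond is cut and the C3''=C4'' alkene is returned to a prenyl group, which gives catechol 15. This cut is preferred to any C–C cut of ring D because it removes ring D in one operation at the very end, needs no protecting group, and has its regiochemistry built in: O3' cannot reach the side chain on C5'. The forward reaction must oxidise the catechol to ortho-quinone 16, shift a C4'' hydrogen to O3' to give ortho-quinone methide 17, and close the 1-oxatriene of 17 to 18.

**Phenol protection (15 ⇒ 14).** The three phenols of 15 are masked as methoxymethyl ethers in 14, so three O–CH2 acetal bonds are cut. One kind of protecting group allows one deprotection. The forward step must cleave three acetals without protonating the prenyl alkene.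

**Ring B to ring C (14 ⇒ 9 + 13).** The C3–C1' bond is cut. This is the most convergent cut: it divides the skeleton into two halves of similar size, a 3-iodochromone 13 and an arylboronate 9, which are the standard partners of a Suzuki–Miyaura isoflavone assembly. A deoxybenzoin construction of ring C would instead need Friedel–Crafts acylation under Lewis-acid conditions that neither the prenyl group nor the acetals would survive.

**Ring C (13 ⇒ 12 ⇒ 11 ⇒ 10).** In 13 the O1–C2 and C3–I bonds are cut, which leads to enaminone 12; iodination and ring closure happen together in the forward direction. The C2–C3 bond of 12 comes from condensation of the acetyl methyl group of 11 with a one-carbon amide acetal. Acetophenone 11 is the mono-protected form of 10, in which the C5 and C7 oxygens of the future ring A are already different.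

**Boronate (9 ⇒ 8 ⇒ 7).** The C1'–B bond is cut back to the C–Br bond of 8 (Miyaura borylation), and the two acetals of 8 back to catechol 7. Bromine is carried from the start because it marks C1' without ambiguity.

**The C3' oxygen (7 ⇒ 5).** The C3'–O bond is traced to a formyl group by a Dakin oxidation through formate 6. The formyl group of 5 therefore serves twice: it blocks one ortho position during the Claisen step and is a latent hydroxyl.

**The prenyl group (5 ⇒ 4).** The C5'–C4'' bond is cut by an aromatic Claisen transform. The [3,3] shift of the 1,1-dimethylallyl ether 4 transposes the allyl unit, so a linear prenyl group arrives only at the single free ortho carbon. Direct C-prenylation of a phenol would give O- and C-alkylation and mixtures of ring positions.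

**The ether (4 ⇒ 3 ⇒ 1 + 2).** Alkene 4 comes from alkyne 3 by semi-hydrogenation. The O–C bond of 3 is cut to the commercial phenol 1 and the tertiary propargylic chloride 2; copper-catalysed etherification is the reliable way to attach a tertiary carbon to a phenol oxygen.

## Alternatives that were turned down

**Alternative 1: aryne annulation of ring A onto a formylacetate.** The cuts are O1–C8a and C4–C4a, so ring C is closed last by bringing ring A in as an aryne. In the forward step a fluoride source releases 3-methoxy-5-(methoxymethoxy)benzyne A2 from an ortho-silyl aryl triflate. The enolate oxygen of methyl 2-[8-(methoxymethoxy)-2,2-dimethyl-2H-chromen-6-yl]-3-oxopropanoate A3 adds to the aryne carbon meta to the methoxy group. The aryl anion, now ortho to the methoxy group, attacks the ester and gives 5-methoxy-7-(methoxymethoxy)-3-[8-(methoxymethoxy)-2,2-dimethyl-2H-chromen-6-yl]-4H-chromen-4-one A1.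

- For: ring C is made in one operation, without palladium, and the usual preference of 3-alkoxyarynes (nucleophile distal to the alkoxy group) gives the right orientation in A1. On convergence at ring C this plan is at least as strong as the cross-coupling chosen here.
- Against: enolates of β-dicarbonyl compounds normally attack arynes through carbon and then give acyl–alkylation products, so the O-arylation needed from A3 is the less usual course. The silyl triflate behind A2 needs its own regiocontrolled multistep synthesis. A3 must already contain ring D, whose styrene-like alkene is exposed to the aryne (ene reaction, [2+2] addition). A1 still has two acetals to remove.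
- Comparison: the chosen route is not shorter, but it assembles the skeleton with routine reactions and places its one uncertain event at the end, where regiochemistry is fixed by the position of the prenyl group.

**Alternative 2: ring A benzannulation on a bromopyranone.** The cuts are C8–C8a and C4a–C5, so ring A is built by a Diels–Alder reaction. 1,1-Dimethoxy-3-(trimethylsilyloxy)buta-1,3-diene A5 would add across the brominated alkene of 3-bromo-5-[8-(methoxymethoxy)-2,2-dimethyl-2H-chromen-6-yl]-4H-pyran-4-one A6, with its CH2 terminus on the β-carbon (future C8a) and its acetal carbon on the bromine-bearing carbon (future C4a). Two eliminations, of the bromide with the neighbouring hydrogen and of one methoxy group, together with desilylation on work-up, would aromatise ring A and give 7-hydroxy-5-methoxy-3-[8-(methoxymethoxy)-2,2-dimethyl-2H-chromen-6-yl]-4H-chromen-4-one A4.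

- For: the 5-methoxy/7-hydroxy pattern of A4 is written by the polarity of diene A5, and the C7 hydroxyl of A4 emerges free. On this point the plan is stronger than the chosen route, which buys the differentiation with acetophenone 10 and carries a protecting group on C7.
- Against: a 4-pyranone such as A6 is a vinylogous ester with some aromatic character and a poor dienophile, and one bromine activates it only weakly. The ketene-acetal diene A5 is more likely to act as a Michael donor. A6 offers two enone double bonds. A6 would have to be made by mono-arylation of a symmetrical dibrominated pyranone. Ring D must again be present early and survive, and one acetal of A4 remains to be cleaved before the target is reached.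
- Comparison: the chosen strategy has no step whose basic feasibility is in doubt before the last one, and the last one follows a well-known reaction manifold, whereas the formation of A4 depends on a cycloaddition with no reliable driving force.

**Alternative 3: dearomatising spiroetherification, then dienone–phenol vinyl shift.** The C4'–O and C5'–C4'' bonds are made indirectly. A trivalent iodine diacetate oxidant would oxidise the C3' phenol of 3-{3-hydroxy-4-[(1Z)-3-hydroxy-3-methylbut-1-en-1-yl]phenyl}-5-methoxy-7-(methoxymethoxy)-4H-chromen-4-one A8. The tertiary hydroxyl then attacks C4' and gives the spiro-dihydrofuran dienone 3-(2,2-dimethyl-6-oxo-1-oxaspiro[4.5]deca-3,7,9-trien-8-yl)-5-methoxy-7-(methoxymethoxy)-4H-chromen-4-one A9. Acid would move the vinyl carbon from C4' to C5' and rearomatise ring B to 3-(8-hydroxy-2,2-dimethyl-2H-chromen-6-yl)-5-methoxy-7-(methoxymethoxy)-4H-chromen-4-one A7.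

- For: no catechol and no ortho-quinone are involved, the oxidant meets only the monophenol of A8 while C7 is still protected, and a vinyl group migrates well. On oxidative chemoselectivity the plan is stronger than the chosen one.
- Against: A8 is a (Z)-ortho-hydroxycinnamyl tertiary alcohol and cyclises in acid directly through O3' to the regioisomeric chromene. Dienones such as A9 dimerise by Diels–Alder reaction. In acid A9 can ionise its allylic spiro C–O bond or migrate oxygen instead of carbon. A8 needs a stereoselective semi-reduction. A7 still needs deprotection, and the two-stage cascade has no close model.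
- Comparison: the chosen strategy ends on the target itself, with regiochemistry secured by the substrate and not by a migration preference.

Key step: step 12

Remark: 1-(2,4-dihydroxy-6-methoxyphenyl)ethan-1-one 10 is taken as a purchasable compound, so the C5 methyl ether and the C7 oxygen of ring A are distinct from the start.

## Route

Step 1
Reactants: 1 5-bromo-2-hydroxybenzaldehyde; 2 3-chloro-3-methylbut-1-yne
Product: 3 5-bromo-2-[(2-methylbut-3-yn-2-yl)oxy]benzaldehyde
Conditions: DBU, CuCl2·2H2O (cat.), MeCN, 0 °C to rt
Reagents that add atoms: none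
Why: Copper-catalysed O-alkylation of a phenol with a tertiary propargylic chloride: DBU forms the phenoxide, and the copper acetylide of 2 ionises to an allenylidene-type electrophile that is captured at the tertiary carbon, which avoids the elimination seen under plain substitution conditions.

Step 2
Reactants: 3 5-bromo-2-[(2-methylbut-3-yn-2-yl)oxy]benzaldehyde
Product: 4 5-bromo-2-[(2-methylbut-3-en-2-yl)oxy]benzaldehyde
Conditions: H2 (1 atm), Pd/CaCO3 poisoned with Pb(OAc)2 (Lindlar catalyst), quinoline, EtOAc, rt
Reagents that add atoms: none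
Why: Lindlar semi-hydrogenation stops at the alkene because the poisoned palladium surface binds the alkyne far better than the alkene; aryl bromide, aldehyde and the allylic C–O bond should be untouched if uptake is stopped after one equivalent.

Step 3
Reactants: 4 5-bromo-2-[(2-methylbut-3-en-2-yl)oxy]benzaldehyde
Product: 5 5-bromo-2-hydroxy-3-(3-methylbut-2-en-1-yl)benzaldehyde
Conditions: PhNEt2, 140 °C
Reagents that add atoms: none
Why: Aromatic Claisen rearrangement: the [3,3] shift joins the CH2 terminus of the 1,1-dimethylallyl ether to the only ortho carbon bearing hydrogen (the other carries the formyl group, the para carbon bromine) and tautomerisation restores the phenol, so the reverse-prenyl ether becomes a linear prenyl group; the amine solvent buffers acid traces that would cyclise the product.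

Step 4
Reactants: 5 5-bromo-2-hydroxy-3-(3-methylbut-2-en-1-yl)benzaldehyde
Product: 7 5-bromo-3-(3-methylbut-2-en-1-yl)benzene-1,2-diol, via aryl formate 6 (not isolated)
Conditions: 30% aq. H2O2, NaOH, THF/H2O, 0 °C to rt, N2; then aq. HCl
Reagents that add atoms: hydrogen peroxide, OO
Why: Dakin oxidation: hydroperoxide anion adds to the formyl group, the electron-rich ortho-phenoxide aryl group migrates to oxygen to give formate 6, and hydroxide hydrolyses it in the same flask; alkaline H2O2 is a nucleophilic oxidant and should not epoxidise the isolated trisubstituted alkene, and exclusion of air limits oxidation of the catechol.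

Step 5
Reactants: 7 5-bromo-3-(3-methylbut-2-en-1-yl)benzene-1,2-diol
Product: 8 5-bromo-1,2-bis(methoxymethoxy)-3-(3-methylbut-2-en-1-yl)benzene
Conditions: MOMCl, i-Pr2NEt, CH2Cl2, 0 °C to rt
Reagents that add atoms: chloromethyl methyl ether, COCCl
Why: O-alkylation of both phenols to mixed acetals; MOM ethers withstand the basic palladium steps that follow and can all be removed in one acidic operation.

Step 6
Reactants: 8 5-bromo-1,2-bis(methoxymethoxy)-3-(3-methylbut-2-en-1-yl)benzene
Product: 9 2-[3,4-bis(methoxymethoxy)-5-(3-methylbut-2-en-1-yl)phenyl]-4,4,5,5-tetramethyl-1,3,2-dioxaborolane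
Conditions: B2pin2, Pd(dppf)Cl2 (cat.), KOAc, 1,4-dioxane, 90 °C
Reagents that add atoms: bis(pinacolato)diboron, CC1(C)OB(OC1(C)C)B1OC(C)(C)C(C)(C)O1
Why: Miyaura borylation: zerovalent palladium adds to the unhindered C–Br bond (both ortho positions carry hydrogen), acetate assists transmetalation with B2pin2, and KOAc is too weak a base to start a Suzuki homocoupling.

Step 7
Reactants: 10 1-(2,4-dihydroxy-6-methoxyphenyl)ethan-1-one
Product: 11 1-[2-hydroxy-6-methoxy-4-(methoxymethoxy)phenyl]ethan-1-one
Conditions: MOMCl (1.05 equiv), i-Pr2NEt, CH2Cl2, 0 °C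
Reagents that add atoms: chloromethyl methyl ether, COCCl
Why: Chemoselective O-alkylation: the C2 hydroxyl is held in a hydrogen bond to the acetyl oxygen and is much less nucleophilic, so one equivalent of MOMCl should react only at the free C4 hydroxyl.

Step 8
Reactants: 11 1-[2-hydroxy-6-methoxy-4-(methoxymethoxy)phenyl]ethan-1-one
Product: 12 (2E)-3-(dimethylamino)-1-[2-hydroxy-6-methoxy-4-(methoxymethoxy)phenyl]prop-2-en-1-one
Conditions: DMF-DMA, toluene, 95 °C
Reagents that add atoms: N,N-dimethylformamide dimethyl acetal, COC(OC)N(C)C
Why: Enaminone condensation: the acetyl methyl group adds to the methoxyiminium ion of the amide acetal and methanol is lost twice, giving the E vinylogous amide that is the usual precursor of 3-substituted chromones.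

Step 9
Reactants: 12 (2E)-3-(dimethylamino)-1-[2-hydroxy-6-methoxy-4-(methoxymethoxy)phenyl]prop-2-en-1-one
Product: 13 3-iodo-5-methoxy-7-(methoxymethoxy)-4H-chromen-4-one
Conditions: I2, pyridine, CHCl3, rt
Reagents that add atoms: iodine, II
Why: Iodocyclisation of a 2-hydroxyaryl enaminone: iodine attacks the nucleophilic α-carbon, the phenol adds to the iminium carbon to close ring C through the O1–C2 bond, and dimethylamine is eliminated; pyridine keeps the medium from becoming acidic enough to cleave the MOM ether.

Step 10
Reactants: 9 2-[3,4-bis(methoxymethoxy)-5-(3-methylbut-2-en-1-yl)phenyl]-4,4,5,5-tetramethyl-1,3,2-dioxaborolane; 13 3-iodo-5-methoxy-7-(methoxymethoxy)-4H-chromen-4-one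
Product: 14 3-[3,4-bis(methoxymethoxy)-5-(3-methylbut-2-en-1-yl)phenyl]-5-methoxy-7-(methoxymethoxy)-4H-chromen-4-one
Conditions: Pd(dppf)Cl2 (5 mol %), aq. K2CO3, 1,4-dioxane, 80 °C
Reagents that add atoms: none
Why: Suzuki–Miyaura coupling: the C3–I bond of the electron-poor chromone adds readily to zerovalent palladium and the carbonate-activated boronate transfers its aryl group; this is the standard isoflavone assembly, and MOM ethers and the prenyl group are inert to it.

Step 11
Reactants: 14 3-[3,4-bis(methoxymethoxy)-5-(3-methylbut-2-en-1-yl)phenyl]-5-methoxy-7-(methoxymethoxy)-4H-chromen-4-one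
Product: 15 3-[3,4-dihydroxy-5-(3-methylbut-2-en-1-yl)phenyl]-7-hydroxy-5-methoxy-4H-chromen-4-one
Conditions: 3 M aq. HCl, MeOH/THF, 40 °C
Reagents that add atoms: none
Why: Acid-catalysed transacetalisation of the three MOM ethers to dimethoxymethane; dilute acid at mild temperature is chosen so that protonation of the prenyl alkene, which leads to a chroman, stays slower than acetal cleavage.

Step 12
Reactants: 15 3-[3,4-dihydroxy-5-(3-methylbut-2-en-1-yl)phenyl]-7-hydroxy-5-methoxy-4H-chromen-4-one
Product: 18 glycyrrhizaisoflavone B, via ortho-quinone 16 (not isolated), via ortho-quinone methide 17 (not isolated)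
Conditions: Ag2O (1.1 equiv), Na2SO4, THF, 0 °C to rt, dark; then Et3N (0.1 equiv), rt
Reagents that add atoms: none
Why: Ag2O removes two electrons and two protons from the 3',4'-catechol, the most electron-rich site of 15, and gives ortho-quinone 16. A hydrogen of the C4'' methylene, which is allylic and vinylogously α to the C3' carbonyl through C5'=C6'–C1'=C2', is then shifted to O3' (amine-assisted), giving ortho-quinone methide 17 with O4'=C4'–C5'=C4''–C3''=C2'' as a 1-oxatriene. Thermal disrotatory oxa-6π electrocyclisation of the Z isomer of 17 forms the O4'–C2'' bond, closes the six-membered ring D and restores the aromatic ring B with the C3' hydroxyl free. The closest known reaction type is the conversion of prenylquinones into chromenols and the oxidative cyclisation of ortho-prenylphenols to 2,2-dimethyl-2H-chromenes, both through ortho-quinone methides. No stereocentre is formed, since C2'' carries two methyl groups. Chemoselectivity should follow from the fact that the lone C7 phenol sits on the electron-poor chromone and cannot form a quinone. Regioselectivity is fixed because only O4' is ortho to C5'; E and Z forms of 17 can equilibrate through 16 and only the Z form closes, the closure being driven by rearomatisation. One equivalent of oxidant is used so that the phenolic product 18 is not oxidised further.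

## Compound list

1 | 5-bromo-2-hydroxybenzaldehyde | O=Cc1cc(Br)ccc1O | starting material
2 | 3-chloro-3-methylbut-1-yne | C#CC(C)(C)Cl | starting material
3 | 5-bromo-2-[(2-methylbut-3-yn-2-yl)oxy]benzaldehyde | O=Cc1cc(Br)ccc1OC(C)(C)C#C | intermediate
4 | 5-bromo-2-[(2-methylbut-3-en-2-yl)oxy]benzaldehyde | O=Cc1cc(Br)ccc1OC(C)(C)C=C | intermediate
5 | 5-bromo-2-hydroxy-3-(3-methylbut-2-en-1-yl)benzaldehyde | O=Cc1cc(Br)cc(CC=C(C)C)c1O | intermediate
6 | 5-bromo-2-hydroxy-3-(3-methylbut-2-en-1-yl)phenyl formate (not isolated) | O=COc1cc(Br)cc(CC=C(C)C)c1O | intermediate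
7 | 5-bromo-3-(3-methylbut-2-en-1-yl)benzene-1,2-diol | Oc1cc(Br)cc(CC=C(C)C)c1O | intermediate
8 | 5-bromo-1,2-bis(methoxymethoxy)-3-(3-methylbut-2-en-1-yl)benzene | COCOc1cc(Br)cc(CC=C(C)C)c1OCOC | intermediate
9 | 2-[3,4-bis(methoxymethoxy)-5-(3-methylbut-2-en-1-yl)phenyl]-4,4,5,5-tetramethyl-1,3,2-dioxaborolane | COCOc1cc(B2OC(C)(C)C(C)(C)O2)cc(CC=C(C)C)c1OCOC | intermediate
10 | 1-(2,4-dihydroxy-6-methoxyphenyl)ethan-1-one | CC(=O)c1c(O)cc(O)cc1OC | starting material
11 | 1-[2-hydroxy-6-methoxy-4-(methoxymethoxy)phenyl]ethan-1-one | CC(=O)c1c(O)cc(OCOC)cc1OC | intermediate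
12 | (2E)-3-(dimethylamino)-1-[2-hydroxy-6-methoxy-4-(methoxymethoxy)phenyl]prop-2-en-1-one | CN(C)/C=C/C(=O)c1c(O)cc(OCOC)cc1OC | intermediate
13 | 3-iodo-5-methoxy-7-(methoxymethoxy)-4H-chromen-4-one | COc1cc(OCOC)cc2occ(I)c(=O)c12 | intermediate
14 | 3-[3,4-bis(methoxymethoxy)-5-(3-methylbut-2-en-1-yl)phenyl]-5-methoxy-7-(methoxymethoxy)-4H-chromen-4-one | COc1cc(OCOC)cc2occ(-c3cc(OCOC)c(OCOC)c(CC=C(C)C)c3)c(=O)c12 | intermediate
15 | 3-[3,4-dihydroxy-5-(3-methylbut-2-en-1-yl)phenyl]-7-hydroxy-5-methoxy-4H-chromen-4-one | COc1cc(O)cc2occ(-c3cc(O)c(O)c(CC=C(C)C)c3)c(=O)c12 | intermediate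
16 | 7-hydroxy-5-methoxy-3-[5-(3-methylbut-2-en-1-yl)-3,4-dioxocyclohexa-1,5-dien-1-yl]-4H-chromen-4-one (ortho-quinone, not isolated) | COc1cc(O)cc2occ(C3=CC(=O)C(=O)C(CC=C(C)C)=C3)c(=O)c12 | intermediate
17 | 7-hydroxy-3-[(3Z)-5-hydroxy-3-(3-methylbut-2-en-1-ylidene)-4-oxocyclohexa-1,5-dien-1-yl]-5-methoxy-4H-chromen-4-one (ortho-quinone methide, not isolated) | COc1cc(O)cc2occ(C3=C/C(=C/C=C(C)C)C(=O)C(O)=C3)c(=O)c12 | intermediate
18 | glycyrrhizaisoflavone B, 7-hydroxy-3-(8-hydroxy-2,2-dimethyl-2H-chromen-6-yl)-5-methoxy-4H-chromen-4-one | COc1cc(O)cc2occ(-c3cc(O)c4c(c3)C=CC(C)(C)O4)c(=O)c12 | target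

## Step count and least certain steps

Total step count: 12. Longest linear sequence: 9 steps (steps 1 to 6, then 10, 11 and 12); the chromone branch (steps 7 to 9) joins at step 10.

**Step 12 (key step).** Ortho-quinone 16 may be consumed by intermolecular processes before it tautomerises to 17: Diels–Alder dimerisation, conjugate addition of unreacted catechol 15 or of the C7 phenoxide, or redox exchange with the product. If tautomerisation is slow, the quinone lives long enough for these to dominate. The basic oxide may also tie up the acidic C7 phenol and stall the oxidation.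

Fallback, from 3 back to 18: ring D is closed by the thermal rearrangement of the aryl propargyl ether, which needs no oxidation of ring B. Baeyer–Villiger oxidation of 3 (mCPBA, CH2Cl2) should give 5-bromo-2-[(2-methylbut-3-yn-2-yl)oxy]phenyl formate F1, and methanolysis (K2CO3, MeOH) then gives 5-bromo-2-[(2-methylbut-3-yn-2-yl)oxy]phenol F2. MOMCl and i-Pr2NEt convert it into 4-bromo-2-(methoxymethoxy)-1-[(2-methylbut-3-yn-2-yl)oxy]benzene F3. Heating this ether in PhNEt2 at 180 °C should give 6-bromo-8-(methoxymethoxy)-2,2-dimethyl-2H-chromene F4 by propargyl Claisen rearrangement to the only free ortho carbon, 1,5-hydrogen shift and oxa-6π closure. Miyaura borylation (B2pin2, Pd(dppf)Cl2, KOAc, dioxane) gives 2-[8-(methoxymethoxy)-2,2-dimethyl-2H-chromen-6-yl]-4,4,5,5-tetramethyl-1,3,2-dioxaborolane F5. Suzuki coupling with 13 (Pd(dppf)Cl2, aq. K2CO3, dioxane) gives 5-methoxy-7-(methoxymethoxy)-3-[8-(methoxymethoxy)-2,2-dimethyl-2H-chromen-6-yl]-4H-chromen-4-one F6, which is the same compound as A1, and dilute HCl in MeOH then removes both acetals to give 18.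

**Step 3.** The tertiary allyl ether may fragment instead of rearranging, by ionisation or retro-ene cleavage of its weak tertiary allylic C–O bond, which would return phenol 1.

Fallback, from 1 back to 5: the allyl group is installed first and extended to prenyl afterwards. Allyl bromide and K2CO3 in acetone give 5-bromo-2-(prop-2-en-1-yloxy)benzaldehyde F7. Claisen rearrangement at 190 °C gives 5-bromo-2-hydroxy-3-(prop-2-en-1-yl)benzaldehyde F8. Cross-metathesis with 2-methylbut-2-ene and (H2IMes)(PCy3)Cl2Ru=CHPh (second-generation Grubbs catalyst) in CH2Cl2 at 40 °C then gives 5.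

**Step 10.** Protodeboronation of the electron-rich boronate and opening of the pyranone ring of 13 by aqueous base at C2 may outrun the coupling.

Fallback, from 8 back to 14: a Negishi coupling without aqueous base. Bromine–lithium exchange on 8 (n-BuLi, THF, −78 °C) and transmetalation with ZnCl2 give [3,4-bis(methoxymethoxy)-5-(3-methylbut-2-en-1-yl)phenyl]zinc chloride F9, which is coupled with 13 (Pd(PPh3)4, THF, rt to 50 °C) to give 14.

**Step 11.** Acid may protonate the prenyl alkene so that the C4' hydroxyl adds to the tertiary cation (chroman formation), or methanol may add to the alkene. This competes because the ortho phenol is freed in the same medium that holds the acid.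

Fallback, from 7 and 13 back to 15: the catechol is masked with fluoride-labile groups and the chromone acetal is removed before the prenyl group is in the molecule. TBSCl and imidazole in DMF convert 7 into 5-bromo-1,2-bis[(tert-butyldimethylsilyl)oxy]-3-(3-methylbut-2-en-1-yl)benzene F10. Miyaura borylation (B2pin2, Pd(dppf)Cl2, KOAc, dioxane) gives 2-{3,4-bis[(tert-butyldimethylsilyl)oxy]-5-(3-methylbut-2-en-1-yl)phenyl}-4,4,5,5-tetramethyl-1,3,2-dioxaborolane F11. Aqueous HCl in MeOH converts 13 into 7-hydroxy-3-iodo-5-methoxy-4H-chromen-4-one F12. Suzuki coupling of the boronate with this iodide (Pd(dppf)Cl2, K3PO4, dioxane/H2O) gives 3-{3,4-bis[(tert-butyldimethylsilyl)oxy]-5-(3-methylbut-2-en-1-yl)phenyl}-7-hydroxy-5-methoxy-4H-chromen-4-one F13. TBAF buffered with AcOH in THF at 0 °C then gives 15.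

## Further compounds

F1 | step 12 | 5-bromo-2-[(2-methylbut-3-yn-2-yl)oxy]phenyl formate | O=COc1cc(Br)ccc1OC(C)(C)C#C
F2 | step 12 | 5-bromo-2-[(2-methylbut-3-yn-2-yl)oxy]phenol | Oc1cc(Br)ccc1OC(C)(C)C#C
F3 | step 12 | 4-bromo-2-(methoxymethoxy)-1-[(2-methylbut-3-yn-2-yl)oxy]benzene | COCOc1cc(Br)ccc1OC(C)(C)C#C
F4 | step 12 | 6-bromo-8-(methoxymethoxy)-2,2-dimethyl-2H-chromene | COCOc1cc(Br)cc2C=CC(C)(C)Oc12
F5 | step 12 | 2-[8-(methoxymethoxy)-2,2-dimethyl-2H-chromen-6-yl]-4,4,5,5-tetramethyl-1,3,2-dioxaborolane | COCOc1cc(B3OC(C)(C)C(C)(C)O3)cc2C=CC(C)(C)Oc12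
F6 | step 12 | 5-methoxy-7-(methoxymethoxy)-3-[8-(methoxymethoxy)-2,2-dimethyl-2H-chromen-6-yl]-4H-chromen-4-one | COCOc1cc(OC)c2c(c1)occ(-c1cc(OCOC)c3OC(C)(C)C=Cc3c1)c2=O
F7 | step 3 | 5-bromo-2-(prop-2-en-1-yloxy)benzaldehyde | O=Cc1cc(Br)ccc1OCC=C
F8 | step 3 | 5-bromo-2-hydroxy-3-(prop-2-en-1-yl)benzaldehyde | O=Cc1cc(Br)cc(CC=C)c1O
F9 | step 10 | [3,4-bis(methoxymethoxy)-5-(3-methylbut-2-en-1-yl)phenyl]zinc chloride | COCOc1cc([Zn]Cl)cc(CC=C(C)C)c1OCOC
F10 | step 11 | 5-bromo-1,2-bis[(tert-butyldimethylsilyl)oxy]-3-(3-methylbut-2-en-1-yl)benzene | CC(C)(C)[Si](C)(C)Oc1cc(Br)cc(CC=C(C)C)c1O[Si](C)(C)C(C)(C)C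
F11 | step 11 | 2-{3,4-bis[(tert-butyldimethylsilyl)oxy]-5-(3-methylbut-2-en-1-yl)phenyl}-4,4,5,5-tetramethyl-1,3,2-dioxaborolane | CC(C)(C)[Si](C)(C)Oc1cc(B2OC(C)(C)C(C)(C)O2)cc(CC=C(C)C)c1O[Si](C)(C)C(C)(C)C
F12 | step 11 | 7-hydroxy-3-iodo-5-methoxy-4H-chromen-4-one | COc1cc(O)cc2occ(I)c(=O)c12
F13 | step 11 | 3-{3,4-bis[(tert-butyldimethylsilyl)oxy]-5-(3-methylbut-2-en-1-yl)phenyl}-7-hydroxy-5-methoxy-4H-chromen-4-one | COc1cc(O)cc2occ(-c3cc(O[Si](C)(C)C(C)(C)C)c(O[Si](C)(C)C(C)(C)C)c(CC=C(C)C)c3)c(=O)c12
A1 | alternative 1 | 5-methoxy-7-(methoxymethoxy)-3-[8-(methoxymethoxy)-2,2-dimethyl-2H-chromen-6-yl]-4H-chromen-4-one | COCOc1cc(OC)c2c(c1)occ(-c1cc(OCOC)c3OC(C)(C)C=Cc3c1)c2=O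
A2 | alternative 1 | 3-methoxy-5-(methoxymethoxy)benzyne (1,2-didehydro-3-methoxy-5-(methoxymethoxy)benzene) | COC1=CC(OCOC)=CC#C1
A3 | alternative 1 | methyl 2-[8-(methoxymethoxy)-2,2-dimethyl-2H-chromen-6-yl]-3-oxopropanoate (racemic, enolisable) | COC(=O)C(C=O)c1cc(OCOC)c2OC(C)(C)C=Cc2c1
A4 | alternative 2 | 7-hydroxy-5-methoxy-3-[8-(methoxymethoxy)-2,2-dimethyl-2H-chromen-6-yl]-4H-chromen-4-one | COc1cc(O)cc2occ(-c3cc(OCOC)c4OC(C)(C)C=Cc4c3)c(=O)c12
A5 | alternative 2 | 1,1-dimethoxy-3-(trimethylsilyloxy)buta-1,3-diene | COC(OC)=CC(=C)O[Si](C)(C)C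
A6 | alternative 2 | 3-bromo-5-[8-(methoxymethoxy)-2,2-dimethyl-2H-chromen-6-yl]-4H-pyran-4-one | O=c1c(Br)cocc1-c1cc(OCOC)c2OC(C)(C)C=Cc2c1
A7 | alternative 3 | 3-(8-hydroxy-2,2-dimethyl-2H-chromen-6-yl)-5-methoxy-7-(methoxymethoxy)-4H-chromen-4-one | COCOc1cc(OC)c2c(c1)occ(-c1cc(O)c3OC(C)(C)C=Cc3c1)c2=O
A8 | alternative 3 | 3-{3-hydroxy-4-[(1Z)-3-hydroxy-3-methylbut-1-en-1-yl]phenyl}-5-methoxy-7-(methoxymethoxy)-4H-chromen-4-one | COCOc1cc(OC)c2c(c1)occ(-c1ccc(/C=C\C(C)(C)O)c(O)c1)c2=O
A9 | alternative 3 | 3-(2,2-dimethyl-6-oxo-1-oxaspiro[4.5]deca-3,7,9-trien-8-yl)-5-methoxy-7-(methoxymethoxy)-4H-chromen-4-one (racemic) | COCOc1cc(OC)c2c(c1)occ(C1=CC(=O)C3(OC(C)(C)C=C3)C=C1)c2=O
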